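If one G took one D, G did nothing else and no step ran back, the summer run could not stop with D left: 4 equiv of G went in over 12 h, yet D reads 31% of its charge at 6.00 d.

the same everywhere: D 0.10 M
- winter: G 1 equiv (fed, over 12 h); run made earlier
- summer: G 4 equiv (fed, over 12 h); run made earlier
- flask: G 2.00 equiv (fed, over 12 h); time 10 d

| run | time / d | D / % | L / % |
|---|---|---|---|
| winter | 0.500 | 85 | 14 |
| winter | 0.833 | 77 | 23 |
| winter | 1.67 | 72 | 25 |
| winter | 3.00 | 75 | 22 |
| winter | 6.00 | 72 | 24 |
| summer | 0.500 | 50 | 42 |
| summer | 0.833 | 35 | 54 |
| summer | 1.67 | 31 | 59 |
| summer | 3.00 | 32 | 58 |
| summer | 6.00 | 31 | 58 |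

(standard deviation of a reading: 1.5 percentage points)

* at 10 d, what has stopped the reaction, if anything has (all of D has reacted / it is still moving / forward and back rates have come level / G has run out first)
* how much of the D has reacted by 10 d
* how much L there is at 10 d, in percent of the D charged
* amount of L if the flask were left three thousand times as long, in percent of the D charged

- the reaction counts as stopped when no species that holds the D changes by six tenths of a point or more over the second half of the time

We read the D columns downward. Winter reaches 72% at 1.67 d, then reads 75% and 72%; summer reaches 31%, then reads 32% and 31%. Within a scatter of 1.5 percentage points, both runs read level from there on.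

Now we read the last row across and write the balance of G. At one G per D reacted, the summer run used 0.690 equiv of its 4 equiv. The remainder either waits beside D or has gone another way.

We reckon with the second case. If G is lost by a first-order path of its own and D falls at a rate in proportion to D times G, then at fixed D charge and feed the logarithm of D charged over D left grows in step with the dose. Winter gives 0.329 equiv⁻¹ and summer 0.293 equiv⁻¹. Their mean, 0.311 equiv⁻¹, is what we call the reach of G: the logarithm of D charged over D left, per equivalent fed.

For the flask, 2.00 equiv of G then leaves 53.7% of D, so 46.3% has reacted. The last summer row shows 84.1% of reacted D as L, which gives us 38.9% of L, with no later change.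

The forecast says G has run out first, with 46% reacted, L at 39.5% and 39.5% in the long run. Of the logarithms following the dose, it says: “which favours G dying, though this isn't conclusive”.

The flask gives G has run out first, with 45.7% reacted, L at 39.7% and 39.7% in the long run.

    G → Z (k = 0.130 h⁻¹)
    D + G → L, rate k2*[D]^1.5*[G] (k = 1.90 M⁻¹·⁵ h⁻¹)
    L ⇌ Q (K = 0.150, k = 0.0990 h⁻¹)

So the forecast stands, and G, though charged at 2.00 equiv, acted as the limiting reagent: at 10.0 d the flask holds G at 0% and D at 54.3%. The D left in this flask gives a reach of 0.305 equiv⁻¹. We carry our 0.311 equiv⁻¹ to the neighbour charged with 0.500 equiv of G, and reckon 85.6% of D left. At 10.0 d that neighbour holds D at 85.4%, G at 0% and L at 12.7%.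

The runs were generated by integration with made-up constants; scatter was added.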